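**Plan**

1. Ring numbering used throughout: C1 (quaternary, CH3 and styryl arm), C2H2, C3H2, C4(CH3)=C5H, C6H (coumarin B). Coumarin A sits on the arm; aryl B and the arm are cis, and both centres are R.
2. Cuts, last to first: the arm CH=CH–aryl A bond (Heck), C4–CH3 (enol triflate methylation), C6–aryl B (conjugate arylation of an enone), then C1–C2 and C5=C6 of the carbocycle (Michael addition, aldol condensation).
3. Enabling feature: quaternary C1 with methyl and a vinyl stub lies in a six-membered ring. C2–C3–C4–C5 is the four-carbon chain of methyl vinyl ketone, and C6–C1(CH3)–CH=CH2 is tiglic aldehyde reacting through its dienamine. The C4 methyl is not the ketone methyl (that carbon becomes C5) and is added later at the carbonyl carbon.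
4. Forward: the carbocycle is closed first; aryl B is added at C6 with the enolate trapped toward C5; the C4 triflate is exchanged for methyl; the vinyl stub is arylated last with the same iodocoumarin that supplies aryl B.
5. Stereochemistry: C1 from the chiral primary amine in step 1; C6 from the chiral diene–rhodium catalyst in step 4; the E alkene from syn insertion and syn β-hydride elimination in step 7.

Key step: step 1

Remark: the amine (step 1) is used as the enantiomer that gives (R)-5. The sense of induction of the diene ligand (step 4) is assigned by analogy only; the ligand antipode that arylates C3 of 5 syn to the vinyl group is the one meant.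

**Step 1**
Reactants: 1 tiglic aldehyde [(E)-2-methylbut-2-enal]; 2 methyl vinyl ketone (but-3-en-2-one)
Product: 5 (4R)-4-ethenyl-4-methylcyclohex-2-en-1-one, via keto aldehyde 3 (not isolated), via ketol 4 (not isolated)
Conditions: 1 (1.5 equiv), tBuCH(NH2)CH2NEt2 (20 mol%; the antipode that gives (R)-5), TfOH (20 mol%), 3-O2NC6H4CO2H (10 mol%), CHCl3, 0 → 25 °C; then 50 °C
Reagents that add atoms: none
Why: Proposed new method: condensation of the primary amine with 1 and γ-deprotonation of the iminium ion should give the s-trans 1-amino-2-methylbuta-1,3-diene (dienamine), whose α-carbon adds to 2 held by the ammonium N–H of the catalyst, forming C1–C2 and the quaternary centre; hydrolysis gives keto aldehyde 3, and enamine or enol formation at the ketone methyl group, attack on the aldehyde and loss of water form C5=C6. The closest known reaction type is the primary-amine-catalysed asymmetric Robinson annulation (Michael addition, aldol condensation) of α,α-disubstituted aldehydes with methyl vinyl ketone, together with the achiral enamine annulation of isobutyraldehyde with the same ketone to 4,4-dimethylcyclohexenone. The six-membered ring closes in a 6-(enolendo)-exo-trig aldol addition, the only closure open to 3 because the aldehyde has no α-hydrogen and the internal α-CH2 of the ketone would give a four-membered ring. C1 is set in the Michael step by the catalyst, whose tert-butyl group blocks one face of the dienamine; the extended geometry (vinyl anti to nitrogen) must be uniform for high selectivity. The step needs α- over γ-attack and over [4+2] cycloaddition: the α-methyl group raises the electron density at the α-carbon, the hydrogen-bonded ketone can reach only that carbon (three atoms from nitrogen), and a secondary enamine N–H tolerates the fully substituted α-carbon.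

**Step 2**
Reactants: 6 dimethoxycoumarin (5,7-dimethoxy-2H-chromen-2-one)
Product: 7 iodocoumarin (8-iodo-5,7-dimethoxy-2H-chromen-2-one)
Conditions: NIS (1.05 equiv), CF3CO2H (cat.), MeCN, 25 °C
Reagents that add atoms: N-iodosuccinimide, O=C1CCC(=O)N1I
Why: Electrophilic aromatic iodination; C8 is para to the 5-methoxy group and ortho to both the 7-methoxy group and the ring oxygen, so it should be the most nucleophilic position, ahead of C6 and the pyranone C3.

**Step 3**
Reactants: 7 iodocoumarin (8-iodo-5,7-dimethoxy-2H-chromen-2-one)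
Product: 8 arylzinc iodide [(5,7-dimethoxy-2-oxo-2H-chromen-8-yl)zinc iodide, LiCl complex in THF, titrated and used as solution]
Conditions: Zn dust (BrCH2CH2Br, Me3SiCl activation), LiCl, THF, 50 °C
Reagents that add atoms: zinc, [Zn]
Why: Direct oxidative insertion of zinc into the aryl C–I bond, assisted by LiCl, which keeps the arylzinc in solution; the lactone is inert to zinc and to the arylzinc formed.

**Step 4**
Reactants: 5 (4R)-4-ethenyl-4-methylcyclohex-2-en-1-one; 8 arylzinc iodide [(5,7-dimethoxy-2-oxo-2H-chromen-8-yl)zinc iodide]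
Product: 9 {[(3R,4R)-3-(5,7-dimethoxy-2-oxo-2H-chromen-8-yl)-4-ethenyl-4-methylcyclohex-1-en-1-yl]oxy}trimethylsilane
Conditions: 8 (1.8 equiv), [RhCl(C2H4)2]2 (2.5 mol%), (1S,4S)-2,5-diphenylbicyclo[2.2.2]octa-2,5-diene (5.5 mol%), Me3SiCl (2 equiv), THF, 20 °C; pentane, filtration, used crude
Reagents that add atoms: chlorotrimethylsilane, C[Si](C)(C)Cl
Why: Rhodium-catalysed asymmetric 1,4-addition of an arylzinc halide with in situ silylation (aryl transfer to monovalent rhodium, insertion of C2=C3 of 5, O-silylation of the oxa-π-allyl rhodium species); the chiral diene, not the weakly differentiated methyl/vinyl pair, sends the aryl group to the face of C3 syn to the vinyl group (the Re face), setting the 3R centre (C6 of the target), and the enol ether fixes the double bond toward C2.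

**Step 5**
Reactants: 9 {[(3R,4R)-3-(5,7-dimethoxy-2-oxo-2H-chromen-8-yl)-4-ethenyl-4-methylcyclohex-1-en-1-yl]oxy}trimethylsilane
Product: 10 (3R,4R)-3-(5,7-dimethoxy-2-oxo-2H-chromen-8-yl)-4-ethenyl-4-methylcyclohex-1-en-1-yl trifluoromethanesulfonate
Conditions: CsF, PhNTf2, DME, 25 °C
Reagents that add atoms: N-phenylbis(trifluoromethanesulfonimide), O=S(=O)(N(c1ccccc1)S(=O)(=O)C(F)(F)F)C(F)(F)F
Why: Fluoride cleaves the O–Si bond to the cesium enolate of defined regiochemistry, which is O-sulfonylated by PhNTf2 present from the start (enol triflate formation from a silyl enol ether), so the double bond stays at C1=C2 and no stereocentre is touched.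

**Step 6**
Reactants: 10 (3R,4R)-3-(5,7-dimethoxy-2-oxo-2H-chromen-8-yl)-4-ethenyl-4-methylcyclohex-1-en-1-yl trifluoromethanesulfonate
Product: 11 vinylcyclohexene (8-[(1R,6R)-6-ethenyl-3,6-dimethylcyclohex-2-en-1-yl]-5,7-dimethoxy-2H-chromen-2-one)
Conditions: Me2Zn (2 equiv), Pd(PPh3)4 (5 mol%), THF, 0 → 50 °C
Reagents that add atoms: dimethylzinc, C[Zn]C
Why: Negishi cross-coupling (oxidative addition of the alkenyl triflate to zerovalent palladium, transmetalation with Me2Zn, reductive elimination) replaces OTf by CH3 without moving the double bond; dimethylzinc alone does not add to the coumarin lactone or the vinyl group.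

**Step 7**
Reactants: 11 vinylcyclohexene (8-[(1R,6R)-6-ethenyl-3,6-dimethylcyclohex-2-en-1-yl]-5,7-dimethoxy-2H-chromen-2-one); 7 iodocoumarin (8-iodo-5,7-dimethoxy-2H-chromen-2-one)
Product: 12 target (8-[(E)-2-[(1R,2R)-2-(5,7-dimethoxy-2-oxo-2H-chromen-8-yl)-1,4-dimethylcyclohex-3-en-1-yl]ethenyl]-5,7-dimethoxy-2H-chromen-2-one)
Conditions: Pd(OAc)2 (10 mol%), P(o-tol)3 (20 mol%), Et3N, DMF, 90 °C
Reagents that add atoms: none
Why: Heck reaction: the arylpalladium iodide from 7 adds to the unsubstituted terminus of the monosubstituted vinyl group, and syn β-hydride elimination, possible only toward the aryl-bearing carbon because C1 is quaternary, gives the E alkene, while the trisubstituted ring alkene is too hindered to compete.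

**Compound list**

1 | tiglic aldehyde [(E)-2-methylbut-2-enal] | C/C=C(\C)C=O | starting material
2 | methyl vinyl ketone (but-3-en-2-one) | CC(=O)C=C | starting material
3 | (2R)-2-ethenyl-2-methyl-5-oxohexanal | C=C[C@@](C=O)(C)CCC(C)=O | intermediate
4 | (4R)-4-ethenyl-3-hydroxy-4-methylcyclohexan-1-one (either C3 epimer) | C=C[C@@]1(C)CCC(=O)CC1O | intermediate
5 | (4R)-4-ethenyl-4-methylcyclohex-2-en-1-one | C=C[C@@]1(C)CCC(=O)C=C1 | intermediate
6 | 5,7-dimethoxy-2H-chromen-2-one (5,7-dimethoxycoumarin) | COc1cc(OC)c2ccc(=O)oc2c1 | starting material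
7 | 8-iodo-5,7-dimethoxy-2H-chromen-2-one | COc1cc(OC)c2ccc(=O)oc2c1I | intermediate
8 | (5,7-dimethoxy-2-oxo-2H-chromen-8-yl)zinc iodide (LiCl complex, THF solution) | COc1cc(OC)c2ccc(=O)oc2c1[Zn]I | intermediate
9 | {[(3R,4R)-3-(5,7-dimethoxy-2-oxo-2H-chromen-8-yl)-4-ethenyl-4-methylcyclohex-1-en-1-yl]oxy}trimethylsilane | C=C[C@@]1(C)CCC(O[Si](C)(C)C)=C[C@H]1c1c(OC)cc(OC)c2ccc(=O)oc12 | intermediate
10 | (3R,4R)-3-(5,7-dimethoxy-2-oxo-2H-chromen-8-yl)-4-ethenyl-4-methylcyclohex-1-en-1-yl trifluoromethanesulfonate | C=C[C@@]1(C)CCC(OS(=O)(=O)C(F)(F)F)=C[C@H]1c1c(OC)cc(OC)c2ccc(=O)oc12 | intermediate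
11 | 8-[(1R,6R)-6-ethenyl-3,6-dimethylcyclohex-2-en-1-yl]-5,7-dimethoxy-2H-chromen-2-one | C=C[C@@]1(C)CCC(C)=C[C@H]1c1c(OC)cc(OC)c2ccc(=O)oc12 | intermediate
12 | 8-[(E)-2-[(1R,2R)-2-(5,7-dimethoxy-2-oxo-2H-chromen-8-yl)-1,4-dimethylcyclohex-3-en-1-yl]ethenyl]-5,7-dimethoxy-2H-chromen-2-one | COc1cc(OC)c2ccc(=O)oc2c1/C=C/[C@@]1(C)CCC(C)=C[C@H]1c1c(OC)cc(OC)c2ccc(=O)oc12 | target

**Count**

Total: 7 steps. Longest linear sequence: 6 steps (6 → 7 → 8 → 9 → 10 → 11 → 12); the branch from 1 and 2 reaches the target in 5 steps.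

**Steps most likely to fail**

Step 1 (proposed new method). Bond formation may occur at the γ-carbon of the dienamine or by [4+2] cycloaddition instead of at the α-carbon. The catalyst amine may be consumed by conjugate addition to the vinyl ketone. A mixture of dienamine geometries would lower the enantiofacial selectivity. The fallback uses known reactions only, sets out from 2 and returns at 5. Methyl vinyl ketone is O-silylated (iPr3SiOTf, Et3N) to 2-(triisopropylsilyloxy)buta-1,3-diene F1. An enantioselective Diels–Alder reaction of F1 with purchased methacrolein, CH2=C(CH3)CHO, follows. The catalyst is the cationic oxazaborolidinium salt from (S)-1-(2-methylphenyl)-3,3-diphenyltetrahydro-1H,3H-pyrrolo[1,2-c][1,3,2]oxazaborole and Tf2NH, or its antipode, in CH2Cl2 at −78 °C. This should give (1S)-1-methyl-4-(triisopropylsilyloxy)cyclohex-3-ene-1-carbaldehyde F2, with the formyl-bearing carbon para to the silyloxy carbon. Wittig methylenation (Ph3P=CH2, THF) gives triisopropyl{[(4S)-4-ethenyl-4-methylcyclohex-1-en-1-yl]oxy}silane F3. Saegusa–Ito oxidation (Pd(OAc)2, MeCN) of the enol ether gives 5. The enol ether must be oxidised as such, because hydrolysis would give the achiral 4-ethenyl-4-methylcyclohexanone.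

Step 4. Aryl transfer and insertion may be slow for an arylzinc with two ortho oxygens at a β-carbon next to a quaternary centre. Protodemetalation of 8, or its addition to the C3=C4 bond of a coumarin, could then take over. Catalyst control over the face may erode if the 1,4-diene unit of 5 displaces the chiral diene from rhodium. The silyl enol ether may hydrolyse, which would lose the enolate regiochemistry. The fallback sets out from 5 and 7 and returns at 10. It is a nickel-catalysed reductive conjugate arylation that needs no arylzinc and no arylrhodium carbometalation. Enone 5, iodide 7 and Et3SiCl with NiCl2(MeOCH2CH2OMe), 2,9-dimethyl-1,10-phenanthroline and Mn powder in DMF should give {[(4R)-3-(5,7-dimethoxy-2-oxo-2H-chromen-8-yl)-4-ethenyl-4-methylcyclohex-1-en-1-yl]oxy}triethylsilane F4 as both C3 epimers, by way of a (1-silyloxyallyl)nickel species. CsF and PhNTf2 as in step 5 then give 10 together with (3S,4R)-3-(5,7-dimethoxy-2-oxo-2H-chromen-8-yl)-4-ethenyl-4-methylcyclohex-1-en-1-yl trifluoromethanesulfonate F5. F5 is removed by chromatography; this fallback gives up catalyst control at C6 and relies on separation of diastereomers.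

Step 7. Coupling of the doubly ortho-substituted aryl iodide at a neopentyl-type vinyl group may be slow, so that reduction of the iodide wins. A palladium hydride may also move the C4=C5 bond into conjugation with aryl B, which would erase the C6 stereocentre. The fallback attaches the arm first, sets out from 5 and 7 and returns at 12. Heck coupling of 7 with the vinyl group of 5 under the step 7 conditions, where no C6 centre or ring trisubstituted alkene exists yet, gives 5,7-dimethoxy-8-[(E)-2-[(1R)-1-methyl-4-oxocyclohex-2-en-1-yl]ethenyl]-2H-chromen-2-one F6. Rhodium-catalysed addition of 8 with Me3SiCl as in step 4 gives 8-[(E)-2-[(1R,2R)-2-(5,7-dimethoxy-2-oxo-2H-chromen-8-yl)-1-methyl-4-(trimethylsilyloxy)cyclohex-3-en-1-yl]ethenyl]-5,7-dimethoxy-2H-chromen-2-one F7. CsF and PhNTf2 give (3R,4R)-3-(5,7-dimethoxy-2-oxo-2H-chromen-8-yl)-4-[(E)-2-(5,7-dimethoxy-2-oxo-2H-chromen-8-yl)ethenyl]-4-methylcyclohex-1-en-1-yl trifluoromethanesulfonate F8. Methylation with Me2Zn and Pd(PPh3)4 as in step 6 gives 12.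

**Further compounds**

F1 | step 1 | 2-(triisopropylsilyloxy)buta-1,3-diene | C=CC(=C)O[Si](C(C)C)(C(C)C)C(C)C
F2 | step 1 | (1S)-1-methyl-4-(triisopropylsilyloxy)cyclohex-3-ene-1-carbaldehyde | O=C[C@@]1(C)CCC(O[Si](C(C)C)(C(C)C)C(C)C)=CC1
F3 | step 1 | triisopropyl{[(4S)-4-ethenyl-4-methylcyclohex-1-en-1-yl]oxy}silane | C=C[C@@]1(C)CCC(O[Si](C(C)C)(C(C)C)C(C)C)=CC1
F4 | step 4 | {[(4R)-3-(5,7-dimethoxy-2-oxo-2H-chromen-8-yl)-4-ethenyl-4-methylcyclohex-1-en-1-yl]oxy}triethylsilane (both C3 epimers) | C=C[C@@]1(C)CCC(O[Si](CC)(CC)CC)=CC1c1c(OC)cc(OC)c2ccc(=O)oc12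
F5 | step 4 | (3S,4R)-3-(5,7-dimethoxy-2-oxo-2H-chromen-8-yl)-4-ethenyl-4-methylcyclohex-1-en-1-yl trifluoromethanesulfonate | C=C[C@@]1(C)CCC(OS(=O)(=O)C(F)(F)F)=C[C@@H]1c1c(OC)cc(OC)c2ccc(=O)oc12
F6 | step 7 | 5,7-dimethoxy-8-[(E)-2-[(1R)-1-methyl-4-oxocyclohex-2-en-1-yl]ethenyl]-2H-chromen-2-one | COc1cc(OC)c2ccc(=O)oc2c1/C=C/[C@@]1(C)CCC(=O)C=C1
F7 | step 7 | 8-[(E)-2-[(1R,2R)-2-(5,7-dimethoxy-2-oxo-2H-chromen-8-yl)-1-methyl-4-(trimethylsilyloxy)cyclohex-3-en-1-yl]ethenyl]-5,7-dimethoxy-2H-chromen-2-one | COc1cc(OC)c2ccc(=O)oc2c1/C=C/[C@@]1(C)CCC(O[Si](C)(C)C)=C[C@H]1c1c(OC)cc(OC)c2ccc(=O)oc12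
F8 | step 7 | (3R,4R)-3-(5,7-dimethoxy-2-oxo-2H-chromen-8-yl)-4-[(E)-2-(5,7-dimethoxy-2-oxo-2H-chromen-8-yl)ethenyl]-4-methylcyclohex-1-en-1-yl trifluoromethanesulfonate | COc1cc(OC)c2ccc(=O)oc2c1/C=C/[C@@]1(C)CCC(OS(=O)(=O)C(F)(F)F)=C[C@H]1c1c(OC)cc(OC)c2ccc(=O)oc12
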